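The one constant I went looking for, when you sent your hunch that the dilute flask would finish cleaner and asked for a quick number, was the fraction of target lost per minute once target was made.

| setting | alder | elm | oak | Monday's | Sunday's |
|---|---|---|---|---|---|
| starting material | 0.15 M | 0.43 M | 0.84 M | 0.80 M | 0.20 M |
| partner | 2 equiv | 2 equiv | 2 equiv | 2.00 equiv | 2.00 equiv |
| catalyst | 0.65 mol% | 0.65 mol% | 0.65 mol% | 0.65 mol% | 0.65 mol% |
| remark | run made earlier | run made earlier | run made earlier |  |  |
| time |  |  |  | 3.0 min | 3.0 min |

- alder (time / s: target / %, over-reaction product / %): 20.0: 50.3, 0.3; 40.0: 86.4, 0; 50.0: 98.1, 1.3; 80.0: 98.8, 2.2; 90.0: 96.8, 1.9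
- elm (time / s: target / %, over-reaction product / %): 20.0: 97.0, 3.1; 40.0: 97.2, 3.4; 50.0: 96.0, 2.5; 80.0: 95.0, 5.0; 90.0: 91.2, 6.6
- oak (time / s: target / %, over-reaction product / %): 10.0: 99.4, 0.7; 25.0: 97.7, 2.7; 40.0: 95.3, 4.3; 60.0: 91.8, 6.7; 90.0: 87.1, 11.9

(scatter of a reading: 1 percentage point)

- where the amount of starting material changes, what is given in equivalents or mol% on it follows

- which one finishes higher in share of target in all that became target or over-reaction product ("neither" within 2 percentage points) (Monday's / Sunday's / neither)
- share of target in all that became target or over-reaction product, Monday's
- share of target in all that became target or over-reaction product, Sunday's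

1. I worked with the fraction of target left, the share of target in target plus over-reaction product. In the oak run target already read 99.4% at 10.0 s, so I treated what followed as loss alone, with one equivalent of partner spare.

2. A steady loss on what is left multiplies fractions, so I took the share as the exponential of minus constant times time. The oak share of 88.0% at 90.0 s gave 0.0854 min⁻¹ for the loss constant, the pseudo-first-order rate at which target goes while partner stands spare.

3. The elm run read 0.0466 min⁻¹, which was 0.546 of the oak value for 0.512 of the oak charge, so I scaled the constant with the charge.

4. Over the full 3.0 min this gave me 78.4% for Monday's flask and 94.1% for Sunday's.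

5. The forecast said Sunday's, with 78% (73% to 82%) for Monday's flask and 94% (92% to 96%) for Sunday's: “Dilution wins.”

The flasks gave 79.6% for Monday's and 94.2% for Sunday's, so Sunday's finished higher, inside both ranges.

    starting material + partner + catalyst → target + catalyst, rate k1*[starting material]*[partner]*[catalyst]/(1 + ([starting material]/sat1)) (2.40 mM, k = 6400 M⁻² s⁻¹)
    partner + target → over-reaction product (k = 0.00180 M⁻¹ s⁻¹)

In Monday's flask the making of target had 100% of its turnover behind it at 0.600 min, when over-reaction had 23% of its own, and over-reaction then went on with target and partner side by side, taking target to 79.6% at 3.00 min. Partner in Monday's flask had by then fallen to 0.796 equivalents, and my exponent of 0.244 stood against the flask's 0.228. The second flask is Monday's with partner cut to 1.20 equiv: with 0.200 equivalents spare instead of one, the loss constant, scaled by that spare partner, gives 95.2%, and the computed flask gave 95.3%, within 2 percentage points of Sunday's 94.2%.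

All runs stem from a simulated flask with made-up constants; the scatter is artificial.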